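**Retrosynthetic overview**
1. 26 ⇐ 25 ⇐ 24: both carbinol centres come from two successive hydroxyl-directed hydride deliveries to an epoxy ene-dione (C5 first, then C2); the acid side chain comes from an allyl group (cross-metathesis, Pinnick).
2. Oxirane ⇐ quinone 19 by catalytic asymmetric nucleophilic epoxidation of its only C–H-bearing C=C (sets C1 and C6).
3. Six-membered carbocycle ⇐ four-membered ring: quinone 19 ⇐ 4-alkynyl-4-hydroxycyclobutenone 17 by a thermal two-atom ring expansion.
4. Enabling feature: ring carbons C2 and C5 both carry oxygen and are para; between them lie the fully substituted C3=C4 and the C6(H)–C1(R) pair. This is the pattern that a cyclobutenone C1(=O)/C4(OH) pair, its C2=C3 bond and an alkyne deliver.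
5. 17 ⇐ diisopropyl squarate 8 plus three carbanions (9, 13, 15) added in a regiochemically programmed order. Ring order: cyclobutene (bought) → cyclohexadienedione (step 5) → oxirane (step 6).

Key step: step 5

Remark: ring locants of the bicyclic compounds follow 7-oxabicyclo[4.1.0]hept-3-ene (C1 = quaternary epoxide carbon, C6 = epoxide CH, C2 and C5 = oxygenated carbons); for step 6 it is assumed that a short screen of the quinine/quinidine-derived catalyst pair identifies the pseudo-enantiomer that gives the (1R,6S)-epoxide.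

**Step 1**
Reactants: 1 hept-1-yne
Product: 3 (1E)-1-iodohept-1-ene, via alkenylalane 2 (not isolated)
Conditions: i-Bu2AlH (1.0 equiv), hexane, 50 °C; then I2, THF, −50 °C → rt
Reagents that add atoms: iodine II
Why: Zweifel-type hydroalumination–iodination: syn addition of Al–H across the terminal alkyne puts aluminium on C1 with E geometry, and iodinolysis of the C–Al bond with retention should give the (E)-iodide.

**Step 2**
Reactants: 4 (4-methoxyphenyl)methanol; 5 tributyl(iodomethyl)stannane
Product: 7 tributyl{[(4-methoxybenzyl)oxy]methyl}stannane, via sodium alkoxide 6 (not isolated)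
Conditions: NaH, THF/DMF, 0 °C; then 5, rt
Reagents that add atoms: none
Why: Williamson ether synthesis: the sodium alkoxide displaces the unhindered primary iodide α to tin by SN2, and the C–Sn bond is inert to alkoxide.

**Step 3**
Reactants: 3 (1E)-1-iodohept-1-ene; 8 3,4-diisopropoxycyclobut-3-ene-1,2-dione (diisopropyl squarate)
Product: 11 3-[(1E)-hept-1-en-1-yl]-4-isopropoxycyclobut-3-ene-1,2-dione, via heptenyllithium 9 (not isolated), via squarate adduct 10 (not isolated)
Conditions: 3, t-BuLi (2.0 equiv), Et2O, −78 °C; added to 8, THF, −78 °C; then 2 M aq. HCl, 0 °C → rt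
Reagents that add atoms: water O
Why: Iodine–lithium exchange proceeds with retention of the E geometry, the vinyllithium adds 1,2 to one squarate carbonyl, and acid ionises the doubly activated tertiary carbinol so that water enters at the vinylogous position with loss of isopropanol (standard conversion of a dialkyl squarate into a 3-alkoxy-4-substituted cyclobutenedione).

**Step 4**
Reactants: 11 3-[(1E)-hept-1-en-1-yl]-4-isopropoxycyclobut-3-ene-1,2-dione; 12 pent-1-en-4-yne; 7 tributyl{[(4-methoxybenzyl)oxy]methyl}stannane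
Product: 17 rac-2-[(1E)-hept-1-en-1-yl]-4-hydroxy-3-{[(4-methoxybenzyl)oxy]methyl}-4-(pent-4-en-1-yn-1-yl)cyclobut-2-en-1-one, via lithium acetylide 13 (not isolated), via monoadduct alkoxide 14 (not isolated), via alkoxymethyllithium 15 (not isolated), via bisadduct dialkoxide 16 (not isolated)
Conditions: 12, n-BuLi, THF, −78 °C; 11 added, −78 °C; then 15 (from 7, n-BuLi, THF, −78 °C) by cannula, −78 °C; then 1 M aq. HCl, 0 °C
Reagents that add atoms: water O
Why: Sequential 1,2-additions to a squaric acid derivative followed by a Stork–Danheiser-type transposition: the acetylide should attack the ketone carbonyl flanked by the isopropoxy carbon (the other carbonyl is a deactivated vinylogous ester), the α-alkoxymethyllithium from tin–lithium exchange then adds to that vinylogous ester carbonyl, and acid ionises the new carbinol with 1,3-transposition and loss of isopropanol, which places the ketone next to the heptenyl carbon and the carbinol next to the CH2OPMB carbon; the carbinol centre is formed racemic and is erased in step 5.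

**Step 5**
Reactants: 17 rac-2-[(1E)-hept-1-en-1-yl]-4-hydroxy-3-{[(4-methoxybenzyl)oxy]methyl}-4-(pent-4-en-1-yn-1-yl)cyclobut-2-en-1-one
Product: 19 2-[(1E)-hept-1-en-1-yl]-3-{[(4-methoxybenzyl)oxy]methyl}-6-(prop-2-en-1-yl)cyclohexa-2,5-diene-1,4-dione, via enynylketene 18 (not isolated)
Conditions: degassed toluene (0.01 M), 110 °C, 1–2 h
Reagents that add atoms: none
Why: Heating opens the cyclobutenone C1–C4 bond in a conrotatory 4π electrocyclic reaction to the (Z)-enynylketene 18, whose ketene carbon then bonds to the remote alkyne carbon; the aryl/aryloxy diradical so formed is quenched by shift of the hydroxyl hydrogen to the ring carbon and gives the quinone directly. The closest known reaction type is the Moore rearrangement of 4-alkynyl-4-hydroxycyclobutenones to 1,4-benzoquinones. One ring is closed, the six-membered carbocycle, in the 6-endo mode (ketene carbon onto the alkyne terminus), so that the four-membered ring grows by the two alkyne carbons. No stereocentre is made: the racemic carbinol carbon of 17 becomes a carbonyl carbon. The step needs outward rotation of the hydroxyl (alkynyl inward, cis to the ketene), secured by the donor OH at C4, and 6-endo instead of 5-exo closure, secured by the non-conjugating CH2 substituent on the alkyne terminus; the PMB ether keeps the primary oxygen from trapping the ketene as a butenolide. The regiochemistry of all four ring substituents is written into the connectivity of 17: C1(=O) and C4(OH) become the para carbonyls, C2/C3 bring heptenyl and CH2OPMB, and the alkyne brings the C–H and the allyl-bearing carbon next to the former C1.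

**Step 6**
Reactants: 19 2-[(1E)-hept-1-en-1-yl]-3-{[(4-methoxybenzyl)oxy]methyl}-6-(prop-2-en-1-yl)cyclohexa-2,5-diene-1,4-dione
Product: 20 (1R,6S)-3-[(1E)-hept-1-en-1-yl]-4-{[(4-methoxybenzyl)oxy]methyl}-1-(prop-2-en-1-yl)-7-oxabicyclo[4.1.0]hept-3-ene-2,5-dione
Conditions: aq. NaOCl (1.5 equiv), cinchona-derived N-(9-anthracenylmethyl)ammonium phase-transfer catalyst (5–10 mol %), chlorobenzene, −10 °C
Reagents that add atoms: sodium hypochlorite [Na+].[O-]Cl
Why: Weitz–Scheffer-type nucleophilic epoxidation of a quinone under chiral phase-transfer catalysis: hypochlorite should add to the only unsubstituted quinone carbon and the enolate closes on oxygen, so that the tetrasubstituted C=C and the isolated alkenes stay untouched, while the ion-paired chiral ammonium cation selects the enantioface and sets both epoxide stereocentres (C1 and C6) at once.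

**Step 7**
Reactants: 20 (1R,6S)-3-[(1E)-hept-1-en-1-yl]-4-{[(4-methoxybenzyl)oxy]methyl}-1-(prop-2-en-1-yl)-7-oxabicyclo[4.1.0]hept-3-ene-2,5-dione; 21 2-methylprop-2-enal (methacrolein)
Product: 22 (2E)-4-[(1R,6S)-3-[(1E)-hept-1-en-1-yl]-4-{[(4-methoxybenzyl)oxy]methyl}-2,5-dioxo-7-oxabicyclo[4.1.0]hept-3-en-1-yl]-2-methylbut-2-enal
Conditions: Hoveyda–Grubbs II (5–10 mol %), 21 (10 equiv), CH2Cl2, 40 °C
Reagents that add atoms: none
Why: Olefin cross-metathesis: the monosubstituted allyl alkene is the only readily initiating olefin (the heptenyl alkene is conjugated to the ene-dione and the ring alkene is tetrasubstituted), and coupling with excess methacrolein should give the trisubstituted enal under thermodynamic control with E geometry (CHO trans to the ring CH2).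

**Step 8**
Reactants: 22 (2E)-4-[(1R,6S)-3-[(1E)-hept-1-en-1-yl]-4-{[(4-methoxybenzyl)oxy]methyl}-2,5-dioxo-7-oxabicyclo[4.1.0]hept-3-en-1-yl]-2-methylbut-2-enal
Product: 23 (2E)-4-[(1R,6S)-3-[(1E)-hept-1-en-1-yl]-4-{[(4-methoxybenzyl)oxy]methyl}-2,5-dioxo-7-oxabicyclo[4.1.0]hept-3-en-1-yl]-2-methylbut-2-enoic acid
Conditions: NaClO2, NaH2PO4, 2-methylbut-2-ene, t-BuOH/H2O, 0 °C → rt
Reagents that add atoms: sodium chlorite [Na+].[O-]Cl=O
Why: Pinnick oxidation: chlorous acid converts only the aldehyde into the acid while 2-methylbut-2-ene scavenges HOCl, and the E geometry, epoxide, PMB ether and ene-dione should survive the buffered conditions.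

**Step 9**
Reactants: 23 (2E)-4-[(1R,6S)-3-[(1E)-hept-1-en-1-yl]-4-{[(4-methoxybenzyl)oxy]methyl}-2,5-dioxo-7-oxabicyclo[4.1.0]hept-3-en-1-yl]-2-methylbut-2-enoic acid
Product: 24 (2E)-4-[(1R,6S)-3-[(1E)-hept-1-en-1-yl]-4-(hydroxymethyl)-2,5-dioxo-7-oxabicyclo[4.1.0]hept-3-en-1-yl]-2-methylbut-2-enoic acid
Conditions: DDQ (1.3 equiv), CH2Cl2/pH 7 buffer (10:1), 0 °C → rt
Reagents that add atoms: none
Why: Oxidative cleavage of the p-methoxybenzyl ether by electron transfer to DDQ and hydrolysis of the oxocarbenium ion; at the ene-dione stage there is no oxidisable allylic alcohol and the diene is electron-poor, which is why the deprotection is placed here and not at the end.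

**Step 10**
Reactants: 24 (2E)-4-[(1R,6S)-3-[(1E)-hept-1-en-1-yl]-4-(hydroxymethyl)-2,5-dioxo-7-oxabicyclo[4.1.0]hept-3-en-1-yl]-2-methylbut-2-enoic acid
Product: 25 (2E)-4-[(1R,5R,6R)-3-[(1E)-hept-1-en-1-yl]-5-hydroxy-4-(hydroxymethyl)-2-oxo-7-oxabicyclo[4.1.0]hept-3-en-1-yl]-2-methylbut-2-enoic acid (ambuic acid)
Conditions: Me4NBH(OAc)3 (3 equiv), MeCN/AcOH (2:1), −40 → −20 °C; aq. Rochelle salt work-up
Reagents that add atoms: none
Why: Hydroxyl-directed triacetoxyborohydride reduction (Evans–Saksena type): the reagent is inert to ketones until it exchanges an acetate for the primary alcohol, which as a β-hydroxy ketone partner can reach only the C5 carbonyl through a six-membered transition state (it is trans to C2 across C3=C4), and the hydride should enter anti to the adjacent epoxide C–O bond (polar Felkin–Anh), giving (5R) with OH syn to the epoxide.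

**Step 11**
Reactants: 25 (2E)-4-[(1R,5R,6R)-3-[(1E)-hept-1-en-1-yl]-5-hydroxy-4-(hydroxymethyl)-2-oxo-7-oxabicyclo[4.1.0]hept-3-en-1-yl]-2-methylbut-2-enoic acid
Product: 26 (2E)-4-[(1S,2R,5R,6R)-3-[(1E)-hept-1-en-1-yl]-2,5-dihydroxy-4-(hydroxymethyl)-7-oxabicyclo[4.1.0]hept-3-en-1-yl]-2-methylbut-2-enoic acid
Conditions: Me4NBH(OAc)3 (8 equiv), MeCN/AcOH (1:1), −20 °C → rt; aq. Rochelle salt work-up
Reagents that add atoms: none
Why: Second hydroxyl-directed triacetoxyborohydride reduction, now across the ring: the C5 hydroxyl on the epoxide face binds boron and delivers hydride over the boat-shaped ring to the same face of the C2 carbonyl, which should place the C2 hydroxyl anti to the epoxide and trans to the C5 hydroxyl, (2R); the primary alcohol cannot reach C2, and excess reagent with acetic acid as co-solvent should keep part of the C5 hydroxyl out of the six-membered borate with the primary alcohol.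

**Compound list**
1 | hept-1-yne | CCCCCC#C | starting material
2 | [(1E)-hept-1-en-1-yl]bis(2-methylpropyl)alumane | CCCCC/C=C/[Al](CC(C)C)CC(C)C | intermediate
3 | (1E)-1-iodohept-1-ene | CCCCC/C=C/I | intermediate
4 | (4-methoxyphenyl)methanol | COc1ccc(CO)cc1 | starting material
5 | tributyl(iodomethyl)stannane | CCCC[Sn](CCCC)(CCCC)CI | starting material
6 | sodium (4-methoxyphenyl)methanolate | COc1ccc(C[O-])cc1.[Na+] | intermediate
7 | tributyl{[(4-methoxybenzyl)oxy]methyl}stannane | CCCC[Sn](CCCC)(CCCC)COCc1ccc(OC)cc1 | intermediate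
8 | 3,4-diisopropoxycyclobut-3-ene-1,2-dione (diisopropyl squarate) | CC(C)OC1=C(OC(C)C)C(=O)C1=O | starting material
9 | [(1E)-hept-1-en-1-yl]lithium | [Li]/C=C/CCCCC | intermediate
10 | lithium 1-[(1E)-hept-1-en-1-yl]-2,3-diisopropoxy-4-oxocyclobut-2-en-1-olate | CCCCC/C=C/C1([O-])C(OC(C)C)=C(OC(C)C)C1=O.[Li+] | intermediate
11 | 3-[(1E)-hept-1-en-1-yl]-4-isopropoxycyclobut-3-ene-1,2-dione | CCCCC/C=C/C1=C(OC(C)C)C(=O)C1=O | intermediate
12 | pent-1-en-4-yne | C=CCC#C | starting material
13 | (pent-4-en-1-yn-1-yl)lithium | [Li]C#CCC=C | intermediate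
14 | lithium 3-[(1E)-hept-1-en-1-yl]-2-isopropoxy-4-oxo-1-(pent-4-en-1-yn-1-yl)cyclobut-2-en-1-olate | CCCCC/C=C/C1=C(OC(C)C)C([O-])(C#CCC=C)C1=O.[Li+] | intermediate
15 | {[(4-methoxybenzyl)oxy]methyl}lithium | [Li]COCc1ccc(OC)cc1 | intermediate
16 | dilithium 4-[(1E)-hept-1-en-1-yl]-3-isopropoxy-1-{[(4-methoxybenzyl)oxy]methyl}-2-(pent-4-en-1-yn-1-yl)cyclobut-3-ene-1,2-diolate | CCCCC/C=C/C1=C(OC(C)C)C([O-])(C#CCC=C)C1([O-])COCc2ccc(OC)cc2.[Li+].[Li+] | intermediate
17 | rac-2-[(1E)-hept-1-en-1-yl]-4-hydroxy-3-{[(4-methoxybenzyl)oxy]methyl}-4-(pent-4-en-1-yn-1-yl)cyclobut-2-en-1-one | CCCCC/C=C/C1=C(COCc2ccc(OC)cc2)C(O)(C#CCC=C)C1=O | intermediate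
18 | (3Z)-2-[(1E)-hept-1-en-1-yl]-4-hydroxy-3-{[(4-methoxybenzyl)oxy]methyl}nona-1,3,8-trien-5-yn-1-one | O=C=C(/C=C/CCCCC)/C(COCc1ccc(OC)cc1)=C(/O)C#CCC=C | intermediate
19 | 2-[(1E)-hept-1-en-1-yl]-3-{[(4-methoxybenzyl)oxy]methyl}-6-(prop-2-en-1-yl)cyclohexa-2,5-diene-1,4-dione | CCCCC/C=C/C1=C(COCc2ccc(OC)cc2)C(=O)C=C(CC=C)C1=O | intermediate
20 | (1R,6S)-3-[(1E)-hept-1-en-1-yl]-4-{[(4-methoxybenzyl)oxy]methyl}-1-(prop-2-en-1-yl)-7-oxabicyclo[4.1.0]hept-3-ene-2,5-dione | CCCCC/C=C/C1=C(COCc3ccc(OC)cc3)C(=O)[C@H]2O[C@@]2(CC=C)C1=O | intermediate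
21 | 2-methylprop-2-enal (methacrolein) | CC(=C)C=O | starting material
22 | (2E)-4-[(1R,6S)-3-[(1E)-hept-1-en-1-yl]-4-{[(4-methoxybenzyl)oxy]methyl}-2,5-dioxo-7-oxabicyclo[4.1.0]hept-3-en-1-yl]-2-methylbut-2-enal | CCCCC/C=C/C1=C(COCc3ccc(OC)cc3)C(=O)[C@H]2O[C@@]2(C/C=C(\C)C=O)C1=O | intermediate
23 | (2E)-4-[(1R,6S)-3-[(1E)-hept-1-en-1-yl]-4-{[(4-methoxybenzyl)oxy]methyl}-2,5-dioxo-7-oxabicyclo[4.1.0]hept-3-en-1-yl]-2-methylbut-2-enoic acid | CCCCC/C=C/C1=C(COCc3ccc(OC)cc3)C(=O)[C@H]2O[C@@]2(C/C=C(\C)C(=O)O)C1=O | intermediate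
24 | (2E)-4-[(1R,6S)-3-[(1E)-hept-1-en-1-yl]-4-(hydroxymethyl)-2,5-dioxo-7-oxabicyclo[4.1.0]hept-3-en-1-yl]-2-methylbut-2-enoic acid | CCCCC/C=C/C1=C(CO)C(=O)[C@H]2O[C@@]2(C/C=C(\C)C(=O)O)C1=O | intermediate
25 | (2E)-4-[(1R,5R,6R)-3-[(1E)-hept-1-en-1-yl]-5-hydroxy-4-(hydroxymethyl)-2-oxo-7-oxabicyclo[4.1.0]hept-3-en-1-yl]-2-methylbut-2-enoic acid (ambuic acid) | CCCCC/C=C/C1=C(CO)[C@@H](O)[C@H]2O[C@@]2(C/C=C(\C)C(=O)O)C1=O | intermediate
26 | (2E)-4-[(1S,2R,5R,6R)-3-[(1E)-hept-1-en-1-yl]-2,5-dihydroxy-4-(hydroxymethyl)-7-oxabicyclo[4.1.0]hept-3-en-1-yl]-2-methylbut-2-enoic acid | CCCCC/C=C/C1=C(CO)[C@@H](O)[C@H]2O[C@@]2(C/C=C(\C)C(=O)O)[C@@H]1O | target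

**Step count**
Total: 11 steps. Longest linear sequence: 10 steps (1, 3, 4, 5, 6, 7, 8, 9, 10, 11).

**Steps most likely to fail, with fallbacks**

Step 5. The diradical formed after ring opening may close in the 5-exo mode, or abstract hydrogen from the doubly allylic CH2, and the alkenyl quinone may decay at the temperature of the rearrangement. The fallback replaces the alkyne by an alkene, so that the ring expansion ends in a concerted 6π electrocyclization to a robust arene. It sets out from 11 (with 12 and 7) and comes back at 19. Pent-1-en-4-yne 12 is hydroaluminated at the alkyne (i-Bu2AlH, hexane, 50 °C) to [(1E)-penta-1,4-dien-1-yl]bis(2-methylpropyl)alumane F1, and iodine gives (1E)-1-iodopenta-1,4-diene F2. Exchange with t-BuLi gives [(1E)-penta-1,4-dien-1-yl]lithium F3, which adds to 11 at the same carbonyl as in step 4 to give lithium 3-[(1E)-hept-1-en-1-yl]-2-isopropoxy-4-oxo-1-[(1E)-penta-1,4-dien-1-yl]cyclobut-2-en-1-olate F4. Methyl triflate traps it as 2-[(1E)-hept-1-en-1-yl]-3-isopropoxy-4-methoxy-4-[(1E)-penta-1,4-dien-1-yl]cyclobut-2-en-1-one F5. Reagent 15 then adds to the vinylogous ester carbonyl to give lithium 4-[(1E)-hept-1-en-1-yl]-3-isopropoxy-2-methoxy-1-{[(4-methoxybenzyl)oxy]methyl}-2-[(1E)-penta-1,4-dien-1-yl]cyclobut-3-en-1-olate F6, and aqueous HCl gives 2-[(1E)-hept-1-en-1-yl]-4-methoxy-3-{[(4-methoxybenzyl)oxy]methyl}-4-[(1E)-penta-1,4-dien-1-yl]cyclobut-2-en-1-one F7. Heating F7 in toluene should open it to a dienylketene that closes and tautomerizes to 2-[(1E)-hept-1-en-1-yl]-4-methoxy-3-{[(4-methoxybenzyl)oxy]methyl}-6-(prop-2-en-1-yl)phenol F8. PhI(OAc)2 in aqueous acetonitrile at 0 °C then oxidizes F8 to quinone 19.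

Step 6. Enantioface discrimination by the ion-paired catalyst may be poor on a trisubstituted benzoquinone, and aqueous base may tautomerize the allyl- and alkoxymethyl-substituted quinone. The fallback moves the epoxidation to a quinone monoketal under homogeneous, non-aqueous tartrate control. It sets out from 11 and comes back at 20. The sequence of the step 5 fallback is followed as far as phenol F8. PhI(OAc)2 in methanol gives 2-[(1E)-hept-1-en-1-yl]-4,4-dimethoxy-3-{[(4-methoxybenzyl)oxy]methyl}-6-(prop-2-en-1-yl)cyclohexa-2,5-dien-1-one F9, with the ketal on the carbon that becomes C5. Tartrate-mediated nucleophilic epoxidation (Ph3COOH, NaHMDS, diisopropyl tartrate of the appropriate hand, toluene, −60 °C) of the only reactive enone C=C should give (1R,6S)-3-[(1E)-hept-1-en-1-yl]-5,5-dimethoxy-4-{[(4-methoxybenzyl)oxy]methyl}-1-(prop-2-en-1-yl)-7-oxabicyclo[4.1.0]hept-3-en-2-one F10. Mild acidic hydrolysis of the ketal (aq. HF, MeCN, 0 °C) returns the route to 20.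

Step 11. Hydride delivery from the C5 hydroxyl across the ring may not be enforced: the hydroxyl may be held in the six-membered borate with the primary alcohol, or a non-directed attack anti to the epoxide may give the C2 epimer. The fallback replaces substrate direction by reagent control. It sets out from 25 and comes back at 26 without a new intermediate: 25 is reduced with a ketoreductase chosen from a commercial panel (NADPH recycling with glucose and glucose dehydrogenase, pH 7 buffer with DMSO), where the enzyme pocket and not the epoxide fixes the face of hydride transfer.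

**Further compounds**
F1 | step 5 | [(1E)-penta-1,4-dien-1-yl]bis(2-methylpropyl)alumane | C=CC/C=C/[Al](CC(C)C)CC(C)C
F2 | step 5 | (1E)-1-iodopenta-1,4-diene | C=CC/C=C/I
F3 | step 5 | [(1E)-penta-1,4-dien-1-yl]lithium | [Li]/C=C/CC=C
F4 | step 5 | lithium 3-[(1E)-hept-1-en-1-yl]-2-isopropoxy-4-oxo-1-[(1E)-penta-1,4-dien-1-yl]cyclobut-2-en-1-olate | CCCCC/C=C/C1=C(OC(C)C)C([O-])(/C=C/CC=C)C1=O.[Li+]
F5 | step 5 | 2-[(1E)-hept-1-en-1-yl]-3-isopropoxy-4-methoxy-4-[(1E)-penta-1,4-dien-1-yl]cyclobut-2-en-1-one | CCCCC/C=C/C1=C(OC(C)C)C(OC)(/C=C/CC=C)C1=O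
F6 | step 5 | lithium 4-[(1E)-hept-1-en-1-yl]-3-isopropoxy-2-methoxy-1-{[(4-methoxybenzyl)oxy]methyl}-2-[(1E)-penta-1,4-dien-1-yl]cyclobut-3-en-1-olate | CCCCC/C=C/C1=C(OC(C)C)C(OC)(/C=C/CC=C)C1([O-])COCc2ccc(OC)cc2.[Li+]
F7 | step 5 | 2-[(1E)-hept-1-en-1-yl]-4-methoxy-3-{[(4-methoxybenzyl)oxy]methyl}-4-[(1E)-penta-1,4-dien-1-yl]cyclobut-2-en-1-one | CCCCC/C=C/C1=C(COCc2ccc(OC)cc2)C(OC)(/C=C/CC=C)C1=O
F8 | step 5 | 2-[(1E)-hept-1-en-1-yl]-4-methoxy-3-{[(4-methoxybenzyl)oxy]methyl}-6-(prop-2-en-1-yl)phenol | CCCCC/C=C/c1c(COCc2ccc(OC)cc2)c(OC)cc(CC=C)c1O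
F9 | step 6 | 2-[(1E)-hept-1-en-1-yl]-4,4-dimethoxy-3-{[(4-methoxybenzyl)oxy]methyl}-6-(prop-2-en-1-yl)cyclohexa-2,5-dien-1-one | CCCCC/C=C/C1=C(COCc2ccc(OC)cc2)C(OC)(OC)C=C(CC=C)C1=O
F10 | step 6 | (1R,6S)-3-[(1E)-hept-1-en-1-yl]-5,5-dimethoxy-4-{[(4-methoxybenzyl)oxy]methyl}-1-(prop-2-en-1-yl)-7-oxabicyclo[4.1.0]hept-3-en-2-one | CCCCC/C=C/C1=C(COCc3ccc(OC)cc3)C(OC)(OC)[C@H]2O[C@@]2(CC=C)C1=O
F0 | step 11 | none | none
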